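Rings are lettered A (2,4,6-trihydroxyphenoxy end) to F. Ring B carries oxygen on C-1, C-3, C-4, C-5 and C-6 and hydrogen only on C-2. The route exploits this by building ring B from dimethyl squarate (C-3 to C-6 with their oxygens) and the vinyl ether of the ring A phenol (C-1, C-2 and the A–O–B oxygen). Heating a 4-siloxy-4-(1-aryloxyvinyl)cyclobutenone opens it to a dienylketene that electrocyclises, forming the C-2–C-3 bond and the aromatic ring B with the C-3 and C-6 oxygens differentiated. The same operation later builds ring D on ring C. The B–C, D–E and E–F ethers come from copper couplings, and sixteen methyl ethers are cleaved last.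

Key step: step 3

Remark: the target is achiral. In rings B and D, C-1 carries the oxygen to the preceding ring and C-6 the oxygen to the following ring. The second cyclobutenone is assembled on the ABC trimer because an aryl bromide on ring C would not survive the vinyl metalation.

Step 1
Reactants: 1 2,4,6-trimethoxyphenol; 2 vinyl acetate
Product: 3 1,3,5-trimethoxy-2-(vinyloxy)benzene
Conditions: [Ir(cod)Cl]2 (1 mol%), Na2CO3 (0.6 equiv), PhMe, 100 °C
Reagents that add atoms: none
Why: Iridium-catalysed transfer vinylation exchanges acetate for aryloxide on the vinyl group under almost neutral conditions, so the hindered phenol should be O-vinylated cleanly; no stereocentre is formed.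

Step 2
Reactants: 3 1,3,5-trimethoxy-2-(vinyloxy)benzene; 4 dimethyl squarate
Product: 7 racemic 4-(tert-butyldimethylsilyloxy)-2,3-dimethoxy-4-[1-(2,4,6-trimethoxyphenoxy)vinyl]cyclobut-2-en-1-one, via vinyllithium 5 (not isolated), via lithium alkoxide 6 (not isolated)
Conditions: t-BuLi (1.05 equiv), THF, −78 °C; cannulate into 4, THF, −78 °C; TBSOTf, −78 → −20 °C
Reagents that add atoms: tert-butyldimethylsilyl trifluoromethanesulfonate, CC(C)(C)[Si](C)(C)OS(=O)(=O)C(F)(F)F
Why: α-Metalation of an enol ether (the O–CH= hydrogen is acidified by the aryloxy oxygen and should be removed at −78 °C before the ring hydrogens), 1,2-addition of the vinyllithium to one of the two equivalent carbonyls of the symmetrical squaric ester and in situ O-silylation of the tertiary alkoxide; the carbinol centre forms as a racemate, which does not matter because it becomes aromatic C-6 in step 3.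

Step 3
Reactants: 7 racemic 4-(tert-butyldimethylsilyloxy)-2,3-dimethoxy-4-[1-(2,4,6-trimethoxyphenoxy)vinyl]cyclobut-2-en-1-one
Product: 10 4-(tert-butyldimethylsilyloxy)-2,3-dimethoxy-5-(2,4,6-trimethoxyphenoxy)phenol (AB dimer), via dienylketene 8 (not isolated), via cyclohexadienone 9 (not isolated)
Conditions: PhMe (degassed), 110 °C, Ar
Reagents that add atoms: none
Why: Heating breaks the bond between the carbonyl carbon and the carbinol carbon in a thermal four-electron conrotatory ring opening; the siloxy donor turns outward, so the aryloxyvinyl group lies cis to the ketene in 8. Ring B then closes by a thermal disrotatory six-electron electrocyclisation between the ketene carbon and the vinyl CH2, which forms the C-2–C-3 bond and gives dienone 9; tautomerisation to phenol 10 makes the sequence irreversible. The closest known reaction type is the Moore rearrangement of 4-alkenyl-4-siloxycyclobutenones derived from squaric esters, including α-alkoxyvinyl cases. No stereocentre is created, and the racemic centre of 7 is lost on aromatisation. The step needs inward rotation of the vinyl group and lasting differentiation of the two para oxygens: the oxygen donor at the carbinol carbon secures the first, and the silyl group, which cannot reach the para oxygen, secures the second (C-6 oxygen silylated, C-3 hydroxyl free). The symmetry of the squarate removes any regiochemical question for the C-4 and C-5 methoxyls.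

Step 4
Reactants: 10 4-(tert-butyldimethylsilyloxy)-2,3-dimethoxy-5-(2,4,6-trimethoxyphenoxy)phenol
Product: 11 tert-butyldimethyl[2,3,4-trimethoxy-6-(2,4,6-trimethoxyphenoxy)phenoxy]silane
Conditions: MeI, K2CO3, acetone, reflux
Reagents that add atoms: iodomethane, CI
Why: Williamson methylation of the only free hydroxyl (C-3 of ring B); the di-ortho-substituted aryl silyl ether should survive anhydrous carbonate.

Step 5
Reactants: 11 tert-butyldimethyl[2,3,4-trimethoxy-6-(2,4,6-trimethoxyphenoxy)phenoxy]silane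
Product: 12 2,3,4-trimethoxy-6-(2,4,6-trimethoxyphenoxy)phenol
Conditions: TBAF, AcOH, THF, 0 °C → rt
Reagents that add atoms: none
Why: Fluoride-mediated desilylation of an aryl silyl ether; the acetic acid buffer keeps the electron-rich phenol protonated and so protects it from air oxidation.

Step 6
Reactants: 13 4-bromo-2,6-dimethoxyphenol; 2 vinyl acetate
Product: 14 5-bromo-1,3-dimethoxy-2-(vinyloxy)benzene
Conditions: [Ir(cod)Cl]2 (1 mol%), Na2CO3 (0.6 equiv), PhMe, 100 °C
Reagents that add atoms: none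
Why: The same iridium-catalysed transfer vinylation as in step 1; the aryl bromide should be inert to the monovalent iridium catalyst at this temperature.

Step 7
Reactants: 12 2,3,4-trimethoxy-6-(2,4,6-trimethoxyphenoxy)phenol; 14 5-bromo-1,3-dimethoxy-2-(vinyloxy)benzene
Product: 15 5-[2,3,4-trimethoxy-6-(2,4,6-trimethoxyphenoxy)phenoxy]-1,3-dimethoxy-2-(vinyloxy)benzene (ABC trimer vinyl ether)
Conditions: CuI (10 mol%), picolinic acid (20 mol%), K3PO4, DMSO, 90 °C, Ar
Reagents that add atoms: none
Why: Ligand-accelerated Ullmann diaryl ether synthesis; the bromide has no ortho substituent, the picolinate system tolerates di-ortho-substituted phenols, and the vinyl ether is stable to base.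

Step 8
Reactants: 15 ABC trimer vinyl ether; 4 dimethyl squarate
Product: 18 racemic 4-(tert-butyldimethylsilyloxy)-2,3-dimethoxy-4-[1-(ABC-aryloxy)vinyl]cyclobut-2-en-1-one (aryl = 2,6-dimethoxy-4-[2,3,4-trimethoxy-6-(2,4,6-trimethoxyphenoxy)phenoxy]phenyl), via vinyllithium 16 (not isolated), via lithium alkoxide 17 (not isolated)
Conditions: t-BuLi (1.05 equiv), THF, −78 °C; cannulate into 4, THF, −78 °C; TBSOTf, −78 → −20 °C
Reagents that add atoms: tert-butyldimethylsilyl trifluoromethanesulfonate, CC(C)(C)[Si](C)(C)OS(=O)(=O)C(F)(F)F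
Why: The same α-metalation of the enol ether, 1,2-addition to the squaric ester and in situ silylation as in step 2; the carbinol centre again forms as a racemate and is lost in step 9.

Step 9
Reactants: 18 racemic ABC-substituted cyclobutenone
Product: 21 ABCD tetramer with ring D C-3 hydroxyl free and C-6 oxygen silylated, via dienylketene 19 (not isolated), via cyclohexadienone 20 (not isolated)
Conditions: PhMe (degassed), 110 °C, Ar
Reagents that add atoms: none
Why: A second Moore rearrangement (conrotatory ring opening, six-electron electrocyclisation, tautomerisation) builds ring D on the ring C oxygen exactly as ring B was built on ring A; no stereocentre is formed.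

Step 10
Reactants: 21 ABCD tetramer phenol (C-6 silyl ether)
Product: 22 ABCD tetramer with ring D C-3 methoxyl and C-6 silyl ether
Conditions: MeI, K2CO3, acetone, reflux
Reagents that add atoms: iodomethane, CI
Why: Williamson methylation of the single free hydroxyl, as in step 4.

Step 11
Reactants: 22 ABCD tetramer silyl ether
Product: 23 ABCD tetramer with free ring D C-6 hydroxyl
Conditions: TBAF, AcOH, THF, 0 °C → rt
Reagents that add atoms: none
Why: Buffered fluoride desilylation of the aryl silyl ether, as in step 5.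

Step 12
Reactants: 13 4-bromo-2,6-dimethoxyphenol; 24 3,4,5-trimethoxyphenylboronic acid
Product: 25 5-bromo-1,3-dimethoxy-2-(3,4,5-trimethoxyphenoxy)benzene (EF bromide)
Conditions: Cu(OAc)2 (1 equiv), pyridine, 4 Å MS, CH2Cl2, air, rt
Reagents that add atoms: none
Why: Chan–Lam oxidative O-arylation, known for di-ortho-substituted phenols; the aryl bromide is inert to divalent copper at room temperature, the para bromine blocks oxidative phenol dimerisation, and dioxygen returns the copper to the divalent state.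

Step 13
Reactants: 23 ABCD tetramer phenol; 25 EF bromide
Product: 26 hexadeca-O-methyl ether of the target (ABCDEF hexamer)
Conditions: CuI (20 mol%), picolinic acid (40 mol%), K3PO4, DMSO, 100 °C, Ar
Reagents that add atoms: none
Why: Ullmann diaryl ether synthesis of the same kind as step 7, joining the hindered ring D phenoxide to the ortho-unsubstituted ring E bromide.

Step 14
Reactants: 26 hexadeca-O-methyl ether
Product: 27 target CNP0218077.0
Conditions: BBr3 (excess), CH2Cl2, −78 °C → rt, Ar; H2O, 0 °C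
Reagents that add atoms: none
Why: Lewis-acid cleavage of all sixteen aryl methyl ethers by BBr3, which leaves diaryl ether bonds intact; the polyphenol should be isolated under argon.

Compound list
1 | 2,4,6-trimethoxyphenol | COc1cc(OC)c(O)c(OC)c1 | starting material
2 | vinyl acetate | CC(=O)OC=C | starting material
3 | 1,3,5-trimethoxy-2-(vinyloxy)benzene | C=COc1c(OC)cc(OC)cc1OC | intermediate
4 | dimethyl squarate | COC1=C(OC)C(=O)C1=O | starting material
5 | 1-(2,4,6-trimethoxyphenoxy)vinyllithium (not isolated) | [Li]C(=C)Oc1c(OC)cc(OC)cc1OC | intermediate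
6 | lithium 2,3-dimethoxy-4-oxo-1-[1-(2,4,6-trimethoxyphenoxy)vinyl]cyclobut-2-en-1-olate, racemic (not isolated) | [Li+].[O-]C1(C(=C)Oc2c(OC)cc(OC)cc2OC)C(OC)=C(OC)C1=O | intermediate
7 | racemic 4-(tert-butyldimethylsilyloxy)-2,3-dimethoxy-4-[1-(2,4,6-trimethoxyphenoxy)vinyl]cyclobut-2-en-1-one | COC1=C(OC)C(O[Si](C)(C)C(C)(C)C)(C(=C)Oc2c(OC)cc(OC)cc2OC)C1=O | intermediate
8 | dienylketene from 7, aryloxyvinyl cis to the ketene (not isolated) | O=C=C(OC)/C(OC)=C(\C(=C)Oc1c(OC)cc(OC)cc1OC)O[Si](C)(C)C(C)(C)C | intermediate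
9 | 4-(tert-butyldimethylsilyloxy)-2,3-dimethoxy-5-(2,4,6-trimethoxyphenoxy)cyclohexa-2,4-dien-1-one (not isolated) | O=C1CC(Oc2c(OC)cc(OC)cc2OC)=C(O[Si](C)(C)C(C)(C)C)C(OC)=C1OC | intermediate
10 | 4-(tert-butyldimethylsilyloxy)-2,3-dimethoxy-5-(2,4,6-trimethoxyphenoxy)phenol | COc1cc(OC)c(Oc2cc(O)c(OC)c(OC)c2O[Si](C)(C)C(C)(C)C)c(OC)c1 | intermediate
11 | tert-butyldimethyl[2,3,4-trimethoxy-6-(2,4,6-trimethoxyphenoxy)phenoxy]silane | COc1cc(OC)c(Oc2cc(OC)c(OC)c(OC)c2O[Si](C)(C)C(C)(C)C)c(OC)c1 | intermediate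
12 | 2,3,4-trimethoxy-6-(2,4,6-trimethoxyphenoxy)phenol | COc1cc(OC)c(Oc2cc(OC)c(OC)c(OC)c2O)c(OC)c1 | intermediate
13 | 4-bromo-2,6-dimethoxyphenol | COc1cc(Br)cc(OC)c1O | starting material
14 | 5-bromo-1,3-dimethoxy-2-(vinyloxy)benzene | C=COc1c(OC)cc(Br)cc1OC | intermediate
15 | 5-[2,3,4-trimethoxy-6-(2,4,6-trimethoxyphenoxy)phenoxy]-1,3-dimethoxy-2-(vinyloxy)benzene | COc1cc(OC)c(Oc2cc(OC)c(OC)c(OC)c2Oc2cc(OC)c(OC=C)c(OC)c2)c(OC)c1 | intermediate
16 | α-lithiated vinyl ether of the ABC trimer (not isolated) | COc1cc(OC)c(Oc2cc(OC)c(OC)c(OC)c2Oc2cc(OC)c(OC([Li])=C)c(OC)c2)c(OC)c1 | intermediate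
17 | lithium alkoxide of the ABC squarate adduct, racemic (not isolated) | COc1cc(OC)c(Oc2cc(OC)c(OC)c(OC)c2Oc2cc(OC)c(OC(=C)C3([O-])C(OC)=C(OC)C3=O)c(OC)c2)c(OC)c1.[Li+] | intermediate
18 | racemic 4-(tert-butyldimethylsilyloxy)-2,3-dimethoxy-4-[1-(ABC-aryloxy)vinyl]cyclobut-2-en-1-one | COc1cc(OC)c(Oc2cc(OC)c(OC)c(OC)c2Oc2cc(OC)c(OC(=C)C3(O[Si](C)(C)C(C)(C)C)C(OC)=C(OC)C3=O)c(OC)c2)c(OC)c1 | intermediate
19 | dienylketene from 18, aryloxyvinyl cis to the ketene (not isolated) | COc1cc(OC)c(Oc2cc(OC)c(OC)c(OC)c2Oc2cc(OC)c(OC(=C)/C(O[Si](C)(C)C(C)(C)C)=C(OC)\C(OC)=C=O)c(OC)c2)c(OC)c1 | intermediate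
20 | cyclohexa-2,4-dienone precursor of ring D (not isolated) | COc1cc(OC)c(Oc2cc(OC)c(OC)c(OC)c2Oc2cc(OC)c(OC3=C(O[Si](C)(C)C(C)(C)C)C(OC)=C(OC)C(=O)C3)c(OC)c2)c(OC)c1 | intermediate
21 | ABCD tetramer, ring D C-3 hydroxyl free, C-6 tert-butyldimethylsilyl ether | COc1cc(OC)c(Oc2cc(OC)c(OC)c(OC)c2Oc2cc(OC)c(Oc3cc(O)c(OC)c(OC)c3O[Si](C)(C)C(C)(C)C)c(OC)c2)c(OC)c1 | intermediate
22 | ABCD tetramer, ring D C-3 methoxyl, C-6 tert-butyldimethylsilyl ether | COc1cc(OC)c(Oc2cc(OC)c(OC)c(OC)c2Oc2cc(OC)c(Oc3cc(OC)c(OC)c(OC)c3O[Si](C)(C)C(C)(C)C)c(OC)c2)c(OC)c1 | intermediate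
23 | ABCD tetramer, ring D C-6 hydroxyl free, all other oxygens methylated | COc1cc(OC)c(Oc2cc(OC)c(OC)c(OC)c2Oc2cc(OC)c(Oc3cc(OC)c(OC)c(OC)c3O)c(OC)c2)c(OC)c1 | intermediate
24 | 3,4,5-trimethoxyphenylboronic acid | COc1cc(B(O)O)cc(OC)c1OC | starting material
25 | 5-bromo-1,3-dimethoxy-2-(3,4,5-trimethoxyphenoxy)benzene | COc1cc(Oc2c(OC)cc(Br)cc2OC)cc(OC)c1OC | intermediate
26 | hexadeca-O-methyl ether of the target | COc1cc(OC)c(Oc2cc(OC)c(OC)c(OC)c2Oc2cc(OC)c(Oc3cc(OC)c(OC)c(OC)c3Oc3cc(OC)c(Oc4cc(OC)c(OC)c(OC)c4)c(OC)c3)c(OC)c2)c(OC)c1 | intermediate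
27 | 4-[4-[2-[3,5-dihydroxy-4-(3,4,5-trihydroxyphenoxy)phenoxy]-3,4,5-trihydroxyphenoxy]-3,5-dihydroxyphenoxy]-5-(2,4,6-trihydroxyphenoxy)benzene-1,2,3-triol (CNP0218077.0) | Oc1cc(O)c(Oc2cc(O)c(O)c(O)c2Oc2cc(O)c(Oc3cc(O)c(O)c(O)c3Oc3cc(O)c(Oc4cc(O)c(O)c(O)c4)c(O)c3)c(O)c2)c(O)c1 | target

Total step count: 14. Longest linear sequence: 12 steps (steps 1–5, 7–11, 13 and 14, from 1).

Steps most likely to fail

1. Step 8. The base may remove ring hydrogens that lie between two oxygens on rings A, B and C instead of the α-vinyl hydrogen, and vinyllithium 16 may lose lithium aryloxide by α-elimination if it warms. The fallback makes 16 regiospecifically by tin–lithium exchange and sets out from 15. The vinyl ether is hydrolysed (1 M HCl, THF, rt) to 2,6-dimethoxy-4-[2,3,4-trimethoxy-6-(2,4,6-trimethoxyphenoxy)phenoxy]phenol F1. Reaction with trichloroethylene (K2CO3, DMF, 70 °C) gives the (E)-1,2-dichlorovinyl ether F2. Treatment with n-BuLi (2.5 equiv, THF, −78 °C, then MeOH) gives the aryl ethynyl ether F3; at this temperature n-BuLi should not touch the ring hydrogens. Hydrostannation with zerovalent palladium (Bu3SnH, Pd(PPh3)4, THF, 0 °C) places tin on the oxygen-bearing carbon and gives the 1-(tributylstannyl)vinyl ether F4. n-BuLi (THF, −78 °C) then gives 16, and the route is rejoined there, leading to 18 as in step 8.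

2. Step 2. The same competition between α-vinyl and ring deprotonation arises, here at the two ring A hydrogens flanked by methoxyls. The fallback sets out from 1 and comes back at 5. Reaction of 1 with trichloroethylene (K2CO3, DMF, 70 °C) gives 2-[(E)-1,2-dichlorovinyloxy]-1,3,5-trimethoxybenzene F5. n-BuLi (2.5 equiv, THF, −78 °C, then MeOH) gives 2-(ethynyloxy)-1,3,5-trimethoxybenzene F6. Bu3SnH with Pd(PPh3)4 (THF, 0 °C) gives tributyl[1-(2,4,6-trimethoxyphenoxy)vinyl]stannane F7. Tin–lithium exchange (n-BuLi, THF, −78 °C) gives 5, which is carried on to 6 and 7 as in step 2.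

3. Step 13. Coupling of a di-ortho-substituted, electron-rich phenoxide with an electron-rich aryl bromide may be slow, so that hydrodebromination of 25 and oxidative decay of the phenoxide take over. The fallback reverses the polarity of the aryl partner and uses oxidative coupling with divalent copper, as in step 12. It sets out from 25 and comes back at 26. Bromine–lithium exchange (n-BuLi, THF, −78 °C), B(OiPr)3 and aqueous HCl give [3,5-dimethoxy-4-(3,4,5-trimethoxyphenoxy)phenyl]boronic acid F8. Chan–Lam coupling of F8 with 23 (Cu(OAc)2, pyridine, 4 Å MS, CH2Cl2, air, rt) should give 26.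

Further compounds
F1 | step 8 | 2,6-dimethoxy-4-[2,3,4-trimethoxy-6-(2,4,6-trimethoxyphenoxy)phenoxy]phenol | COc1cc(OC)c(Oc2cc(OC)c(OC)c(OC)c2Oc2cc(OC)c(O)c(OC)c2)c(OC)c1
F2 | step 8 | (E)-1,2-dichlorovinyl ether of F1 | COc1cc(OC)c(Oc2cc(OC)c(OC)c(OC)c2Oc2cc(OC)c(O/C(Cl)=C\Cl)c(OC)c2)c(OC)c1
F3 | step 8 | ethynyl ether of F1 | COc1cc(OC)c(Oc2cc(OC)c(OC)c(OC)c2Oc2cc(OC)c(OC#C)c(OC)c2)c(OC)c1
F4 | step 8 | 1-(tributylstannyl)vinyl ether of F1 | COc1cc(OC)c(Oc2cc(OC)c(OC)c(OC)c2Oc2cc(OC)c(OC(=C)[Sn](CCCC)(CCCC)CCCC)c(OC)c2)c(OC)c1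
F5 | step 2 | 2-[(E)-1,2-dichlorovinyloxy]-1,3,5-trimethoxybenzene | COc1cc(OC)c(O/C(Cl)=C\Cl)c(OC)c1
F6 | step 2 | 2-(ethynyloxy)-1,3,5-trimethoxybenzene | COc1cc(OC)c(OC#C)c(OC)c1
F7 | step 2 | tributyl[1-(2,4,6-trimethoxyphenoxy)vinyl]stannane | COc1cc(OC)c(OC(=C)[Sn](CCCC)(CCCC)CCCC)c(OC)c1
F8 | step 13 | [3,5-dimethoxy-4-(3,4,5-trimethoxyphenoxy)phenyl]boronic acid | COc1cc(Oc2c(OC)cc(B(O)O)cc2OC)cc(OC)c1OC
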